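Late in the west run Z had sunk to 9.0% at 10.0 d. There L, a complex taking up incoming ligand E to give Z (one ligand exchanged) and then Q (two exchanged), was charged at 1.3 M, against 0.64 M in the south run and the flask, with 1.20 equiv of E in each.

| run | time / d | Z / % | Q / % |
|---|---|---|---|
| south | 0.208 | 19.8 | 3.6 |
| south | 0.625 | 28.3 | 15.0 |
| south | 2.00 | 23.8 | 32.9 |
| south | 8.00 | 13.1 | 43.5 |
| west | 0.208 | 26.7 | 9.6 |
| west | 0.625 | 27.0 | 26.4 |
| west | 3.00 | 15.2 | 43.1 |
| west | 10.0 | 9.0 | 44.9 |

(standard deviation of a reading: 0.3 percentage points)

- when, up to 15 d, the flask holds most Z
- the amount of Z, in percent of the L charged, at that time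

I turned the question round: a late best time needs Z above its early readings late in the flask. I assumed bimolecular (second-order) steps, so that at equal equivalents, equal clock values, clock being charged L times time, mean equal composition. West's last reading then stands for the flask at 20.3 d, later than the 15 d allowed, and shows about a third of south's highest reading, 28.3%. So the flask stands far from a late best.

West's readings at 0.208 d and 0.625 d are nearly equal, 26.7% and 27.0%, so they straddle the maximum. Their geometric-mean clock, the peak clock 675 M·min, read off these scattered readings, gave my estimate of the flask's peak: 0.732 d.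

The forecast said “one early maximum and nothing later”, with 28.6% (28.1% to 29.3%) at 0.8 d (0.62 d to 0.98 d), a time later than mine.

The flask gave 28.6% at 0.747 d, a clock of 688 M·min against the carried 675 M·min. It is worth stopping near that time: by 15.0 d its Z stands at 10.1%. J is the leaving ligand, D the other product.

    L + E → J + Z (k = 0.00138 M⁻¹ min⁻¹)
    Z + E → J + Q (k = 0.00159 M⁻¹ min⁻¹)
    L + Z → D (k = 5.83 × 10⁻⁴ M⁻¹ min⁻¹)

At 0.398 d the flask made Z 1.54 times as fast as it used it, each step taken net. At 15.0 d that ratio was 0.0626. For a neighbour flask with L at 1.6 M and the same equivalents of E, the peak clock gives a peak near 0.293 d at the flask's height, and the neighbour's 15 d equals 37.5 d of the flask, between the flask's 10.1% at 15.0 d and 5.35% at 150 d. Computed, that neighbour flask gives a best of 28.6%, about the same as the flask's, and ends at 7.03% Z.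

The data were computed for substances that don't exist; scatter was added.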